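**Plan**
Numbering is that of the chromene (O1, C2, C3, C4, C4a, C5 to C8, C8a); ring A is the carbocycle C4a–C5–C6–C7–C8–C8a.
Enabling feature: C5 is a ketone carbon bonded to the quaternary C4a and to the acyl-bearing C6, and C4a is allylic to the C3=C4 alkene of the pyran ring. This is the pattern left when an acylpalladium adds across a C4a=C4 alkene and the metal leaves with a hydrogen from C3.
Retrosynthesis: first the O-methyl of an enol ether on the isobutyryl oxygen; then C5–C6 and C4a–C5 together (C5 leaves as carbon monoxide, ring A opens to a C6 vinyl iodide and a 2-ylidene-5,6-dihydropyran); then C8–C8a.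
Forward: the pyran ring is made first as an α-prenyl unsaturated δ-lactone (Z-selective olefination, lactonisation); the iodo enone comes from an ynone by methanol addition, iodination and α′-prenylation.
Claisen union and dehydration give the open precursor; ring A closes in the carbonylative Heck step; hydrolysis of the enol ether frees the β-triketone.
Stereochemistry: the only stereocentre, (R)-C4a, is set in the ring closure by a chiral bisphosphine on palladium and, being quaternary, cannot be lost afterwards.

Key step: step 9

Remark: the β-triketone is masked as the methyl enol ether on the isobutyryl oxygen (not on O7), because kinetic α′-enolate chemistry of a β-methoxy enone gives this regioisomer without ambiguity and either enol ether hydrolyses to the same triketone.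
Remark: the tetrasubstituted C8=C8a enol ether of the cyclisation precursor is drawn with C7 cis to C4a, as the closure needs; as a push–pull alkene it is assumed to equilibrate under the acidic dehydration and the palladium conditions.

**Step 1**
Reactants: 1 methyl 2-[bis(2,2,2-trifluoroethoxy)phosphoryl]acetate; 2 1-bromo-3-methylbut-2-ene (prenyl bromide)
Product: 3 methyl 2-[bis(2,2,2-trifluoroethoxy)phosphoryl]-5-methylhex-4-enoate
Conditions: NaH, THF, 0 °C; then 2, 0 °C → rt
Reagents that add atoms: none
Why: SN2 C-alkylation of the stabilised phosphonoacetate carbanion by an allylic bromide, the usual way to α-substituted Still–Gennari reagents, with a slight excess of 1 to suppress double alkylation.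

**Step 2**
Reactants: 4 3-methylbutane-1,3-diol
Product: 5 3-hydroxy-3-methylbutanal
Conditions: TEMPO (10 mol %), PhI(OAc)2, CH2Cl2, rt; used at once
Reagents that add atoms: none
Why: TEMPO-catalysed (oxoammonium) oxidation is selective for the primary alcohol, stops at the aldehyde and cannot touch the tertiary alcohol.

**Step 3**
Reactants: 3 methyl 2-[bis(2,2,2-trifluoroethoxy)phosphoryl]-5-methylhex-4-enoate; 5 3-hydroxy-3-methylbutanal
Product: 7 6,6-dimethyl-3-(3-methylbut-2-enyl)-5,6-dihydro-2H-pyran-2-one, via (Z)-hydroxy ester 6 (not isolated)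
Conditions: KHMDS, 18-crown-6, THF, −78 °C; then 5; work-up; PPTS (cat.), PhMe, 80 °C
Reagents that add atoms: none
Why: The Still–Gennari variant of the Horner–Wadsworth–Emmons olefination should give the (Z)-trisubstituted enoate, in which the tertiary hydroxyl and the ester are cis and lactonise under mild acid with loss of methanol.

**Step 4**
Reactants: 8 3-methylbut-1-yne; 9 N-methoxy-N-methylacetamide
Product: 10 5-methylhex-3-yn-2-one
Conditions: n-BuLi, THF, −78 °C; then 9, −78 → 0 °C; cold 1 M HCl
Reagents that add atoms: none
Why: Weinreb ketone synthesis, in which the lithium acetylide adds once and the chelated adduct releases the ynone only on acidic work-up, which also keeps the liberated amine protonated.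

**Step 5**
Reactants: 10 5-methylhex-3-yn-2-one
Product: 11 (3E)-4-methoxy-5-methylhex-3-en-2-one
Conditions: MeOH, PMe3 (10 mol %), CH2Cl2, 0 °C → rt
Reagents that add atoms: methanol (SMILES CO)
Why: Phosphine-catalysed conjugate (oxa-Michael) addition of methanol to the ynone puts the methoxy group regiospecifically on the isopropyl-bearing β-carbon and should give the thermodynamically preferred (E)-β-methoxy enone.

**Step 6**
Reactants: 11 (3E)-4-methoxy-5-methylhex-3-en-2-one
Product: 12 (3Z)-3-iodo-4-methoxy-5-methylhex-3-en-2-one
Conditions: NIS, MeCN, 0 °C → rt, dark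
Reagents that add atoms: N-iodosuccinimide (SMILES O=C1CCC(=O)N1I)
Why: Electrophilic α-iodination of a vinylogous ester through its oxocarbenium ion, loss of the α-proton restoring the push–pull alkene with iodine cis to methoxy, as α-iodo-β-methoxyacrylates form.

**Step 7**
Reactants: 12 (3Z)-3-iodo-4-methoxy-5-methylhex-3-en-2-one; 2 1-bromo-3-methylbut-2-ene
Product: 13 (3Z)-4-iodo-3-methoxy-2,9-dimethyldeca-3,8-dien-5-one
Conditions: LDA, THF, −78 °C; then 2, −78 → −20 °C
Reagents that add atoms: none
Why: Stork–Danheiser-type kinetic α′-deprotonation of the β-methoxy enone at its methyl group and SN2 alkylation of the cross-conjugated enolate by the allylic bromide, the amide base leaving the vinyl iodide untouched.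

**Step 8**
Reactants: 13 (3Z)-4-iodo-3-methoxy-2,9-dimethyldeca-3,8-dien-5-one; 7 6,6-dimethyl-3-(3-methylbut-2-enyl)-5,6-dihydro-2H-pyran-2-one
Product: 15 (3Z,6E)-6-[6,6-dimethyl-3-(3-methylbut-2-enyl)-5,6-dihydro-2H-pyran-2-ylidene]-4-iodo-3-methoxy-2,9-dimethyldeca-3,8-dien-5-one, via hydroxy diketone 14 (not isolated)
Conditions: LDA, THF, −78 °C; then 7, −78 → 0 °C; AcOH; then PPTS (cat.), 4 Å MS, CH2Cl2, rt
Reagents that add atoms: none
Why: Crossed Claisen condensation of the kinetic α′-enolate with the lactone carbonyl (the ring-opened tertiary alkoxide deprotonates the new β-diketone and drives the equilibrium), followed by acid-catalysed re-closure to the cyclic hemiketal and dehydration toward the acidic C8–H to give the push–pull 2-ylidene dihydropyran.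

**Step 9**
Reactants: 15 (3Z,6E)-6-[6,6-dimethyl-3-(3-methylbut-2-enyl)-5,6-dihydro-2H-pyran-2-ylidene]-4-iodo-3-methoxy-2,9-dimethyldeca-3,8-dien-5-one; 16 carbon monoxide
Product: 17 (4aR,6Z)-6-(1-methoxy-2-methylpropylidene)-2,2-dimethyl-4a,8-bis(3-methylbut-2-enyl)-4aH-chromene-5,7(6H)-dione
Conditions: Pd2(dba)3·CHCl3 (5 mol %), BINAP (12 mol %, whichever enantiomer leads to the 4aR product), Ag3PO4 (1.2 equiv), CO (5 atm), DMA, 60 °C
Reagents that add atoms: none
Why: Proposed new method: zerovalent palladium carrying BINAP adds oxidatively to the C6–I bond of the α-iodo enone, Ag3PO4 removes the iodide so that carbon monoxide inserts into a cationic vinylpalladium, and the acylpalladium adds syn across the C4a=C4 alkene of the dihydropyran, after which syn β-hydride elimination of a C3 hydrogen gives the C3=C4 alkene and the phosphate takes up the proton. The closest known reaction types are the carbonylative Heck cyclisation (cyclic acylpalladation) of alkenyl iodides onto tethered alkenes and the asymmetric intramolecular Heck reaction that forms quaternary carbons; neither has been shown on the ring alkene of a 2-ylidene dihydropyran. Ring A closes in a 6-exo-trig mode, the new carbonyl carbon C5 bonding to C6 and to C4a. The (R) configuration at C4a is fixed in the migratory insertion, where the axially chiral bisphosphine on the cationic metal distinguishes the two faces of the ring alkene; the sense of induction cannot be predicted safely, so the BINAP antipode that gives (R) would be settled in a first run. The step needs CO uptake before direct 5-exo carbopalladation (CO pressure; an α-acyl vinylpalladium inserts slowly), insertion into C4a=C4 and not into the prenyl alkene on C8 (the ring alkene ends an all-sp2 tether next to the acyl carbon and leaves palladium on a secondary carbon, whereas the prenyl path would put the bulky ligated metal on a tertiary carbon), and elimination toward C3 only, which is assured because C4a carries no hydrogen. Because the C6–C7 bond rotates freely, the geometry of the methoxy-bearing alkene does not matter for the closure.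

**Step 10**
Reactants: 17 (4aR,6Z)-6-(1-methoxy-2-methylpropylidene)-2,2-dimethyl-4a,8-bis(3-methylbut-2-enyl)-4aH-chromene-5,7(6H)-dione
Product: 18 (4aR)-7-hydroxy-2,2-dimethyl-4a,8-bis(3-methylbut-2-enyl)-6-(2-methylpropanoyl)-4aH-chromen-5-one
Conditions: 1 M aq. HCl, THF, 0 °C → rt
Reagents that add atoms: water (SMILES O)
Why: Acid-catalysed hydrolysis of the enol ether of a 2-acyl-1,3-dione (water adds at the methoxy-bearing carbon, methanol leaves) releases the enolised β-triketone, which is the target tautomer, and the quaternary C4a cannot epimerise.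

**Compound list**
1 | methyl 2-[bis(2,2,2-trifluoroethoxy)phosphoryl]acetate | COC(=O)CP(=O)(OCC(F)(F)F)OCC(F)(F)F | starting material
2 | 1-bromo-3-methylbut-2-ene (prenyl bromide) | CC(C)=CCBr | starting material
3 | methyl 2-[bis(2,2,2-trifluoroethoxy)phosphoryl]-5-methylhex-4-enoate (racemic) | COC(=O)C(CC=C(C)C)P(=O)(OCC(F)(F)F)OCC(F)(F)F | intermediate
4 | 3-methylbutane-1,3-diol | CC(C)(O)CCO | starting material
5 | 3-hydroxy-3-methylbutanal | CC(C)(O)CC=O | intermediate
6 | methyl (2Z)-5-hydroxy-5-methyl-2-(3-methylbut-2-enyl)hex-2-enoate | COC(=O)/C(CC=C(C)C)=C\CC(C)(C)O | intermediate (not isolated)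
7 | 6,6-dimethyl-3-(3-methylbut-2-enyl)-5,6-dihydro-2H-pyran-2-one | CC(C)=CCC1=CCC(C)(C)OC1=O | intermediate
8 | 3-methylbut-1-yne | CC(C)C#C | starting material
9 | N-methoxy-N-methylacetamide | CC(=O)N(C)OC | starting material
10 | 5-methylhex-3-yn-2-one | CC(C)C#CC(C)=O | intermediate
11 | (3E)-4-methoxy-5-methylhex-3-en-2-one | CC(C)/C(OC)=C\C(C)=O | intermediate
12 | (3Z)-3-iodo-4-methoxy-5-methylhex-3-en-2-one | CC(C)/C(OC)=C(/I)C(C)=O | intermediate
13 | (3Z)-4-iodo-3-methoxy-2,9-dimethyldeca-3,8-dien-5-one | CC(C)/C(OC)=C(/I)C(=O)CCC=C(C)C | intermediate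
14 | (3Z,8Z)-11-hydroxy-4-iodo-3-methoxy-2,11-dimethyl-6,8-bis(3-methylbut-2-enyl)dodeca-3,8-diene-5,7-dione (C6 epimers, in equilibrium with its cyclic hemiketal) | CC(C)/C(OC)=C(/I)C(=O)C(CC=C(C)C)C(=O)/C(CC=C(C)C)=C\CC(C)(C)O | intermediate (not isolated)
15 | (3Z,6E)-6-[6,6-dimethyl-3-(3-methylbut-2-enyl)-5,6-dihydro-2H-pyran-2-ylidene]-4-iodo-3-methoxy-2,9-dimethyldeca-3,8-dien-5-one | CC(C)/C(OC)=C(/I)C(=O)/C(CC=C(C)C)=C1/OC(C)(C)CC=C1CC=C(C)C | intermediate
16 | carbon monoxide | [C-]#[O+] | starting material
17 | (4aR,6Z)-6-(1-methoxy-2-methylpropylidene)-2,2-dimethyl-4a,8-bis(3-methylbut-2-enyl)-4aH-chromene-5,7(6H)-dione | CC(C)=CCC1=C2OC(C)(C)C=C[C@@]2(CC=C(C)C)C(=O)/C(=C(\OC)C(C)C)C1=O | intermediate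
18 | (4aR)-7-hydroxy-2,2-dimethyl-4a,8-bis(3-methylbut-2-enyl)-6-(2-methylpropanoyl)-4aH-chromen-5-one (CNP0119032.1) | CC(C)=CCC1=C2OC(C)(C)C=C[C@@]2(CC=C(C)C)C(=O)C(C(=O)C(C)C)=C1O | target

**Step count and risks**
Total steps: 10. Longest linear sequence: 7 steps (steps 4 to 10, from 8 to 18).

Most likely to fail, first: step 9. The acylpalladium may insert into the prenyl alkene on C8 instead of the ring alkene, carbopalladation may precede carbon monoxide uptake, or facial selectivity in the insertion may be low. The fallback sets out from 15. The vinyl iodide is methoxycarbonylated (PdCl2(PPh3)2, Et3N, CO 1 atm, MeOH, 50 °C), solvent methanol trapping the acylpalladium before it can insert, to give methyl (2Z)-2-{(2E)-2-[6,6-dimethyl-3-(3-methylbut-2-enyl)-5,6-dihydro-2H-pyran-2-ylidene]-5-methylhex-4-enoyl}-3-methoxy-4-methylpent-2-enoate F1. LDA in THF (−78 → 0 °C) then removes a C3 proton of the dihydropyran, and the extended enolate acylates itself at C4a in a Dieckmann-type Claisen closure of ring A, the alkene moving to C3=C4, to give the racemic ring-closed enol ether F2. Preparative HPLC on a chiral stationary phase would then supply the (R)-enantiomer, and the route is rejoined at 17.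

Second: step 8. The enolate may add in conjugate fashion to the unsaturated lactone or deprotonate its γ-position instead of attacking the carbonyl, and in the acid stage the diketone enol may close onto its own methoxy-bearing carbon with loss of methanol (4-pyranone formation) instead of the hemiketal dehydrating. The fallback sets out from 7. DIBAL-H (CH2Cl2, −78 °C) reduces it to 6,6-dimethyl-3-(3-methylbut-2-enyl)-5,6-dihydro-2H-pyran-2-ol F3. Its lithium alkoxide (LiHMDS) is treated with the lithium enolate of 13 (LDA, THF, −78 → −20 °C), which adds 1,2 to the ring-opened (Z)-enal in an aldol reaction to give (3Z,8Z)-7,11-dihydroxy-4-iodo-3-methoxy-2,11-dimethyl-6,8-bis(3-methylbut-2-enyl)dodeca-3,8-dien-5-one F4 as a diastereomer mixture. Dess–Martin periodinane (NaHCO3, CH2Cl2) oxidises only the secondary allylic alcohol and so returns the route at 14, which is dehydrated as in the second half of step 8.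

Third: step 3. The β-hydroxy aldehyde may dehydrate under the basic conditions before olefination, and Z selectivity may erode with the α-branched phosphonate, the E ester being unable to lactonise. The fallback sets out from 2 and fixes the alkene geometry by ring formation. Commercial triethyl phosphonoacetate is alkylated with 2 (NaH, THF) to ethyl 2-(diethoxyphosphoryl)-5-methylhex-4-enoate F5. Horner–Wadsworth–Emmons methylenation with aqueous formaldehyde and K2CO3 gives ethyl 5-methyl-2-methylidenehex-4-enoate F6, and LiOH in THF–water gives 5-methyl-2-methylidenehex-4-enoic acid F7. Steglich esterification (DCC, DMAP, CH2Cl2) with commercial 2-methylpent-4-en-2-ol gives 2-methylpent-4-en-2-yl 5-methyl-2-methylidenehex-4-enoate F8. Ring-closing metathesis with the second-generation Grubbs catalyst (PhMe, 80 °C) between the terminal alkene and the acrylate alkene should then give the lactone, and the route is rejoined at 7.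

**Further compounds**
F1 | step 9 | methyl (2Z)-2-{(2E)-2-[6,6-dimethyl-3-(3-methylbut-2-enyl)-5,6-dihydro-2H-pyran-2-ylidene]-5-methylhex-4-enoyl}-3-methoxy-4-methylpent-2-enoate | CC(C)/C(OC)=C(/C(=O)OC)C(=O)/C(CC=C(C)C)=C1/OC(C)(C)CC=C1CC=C(C)C
F2 | step 9 | racemic (6Z)-6-(1-methoxy-2-methylpropylidene)-2,2-dimethyl-4a,8-bis(3-methylbut-2-enyl)-4aH-chromene-5,7(6H)-dione | CC(C)=CCC1=C2OC(C)(C)C=CC2(CC=C(C)C)C(=O)/C(=C(\OC)C(C)C)C1=O
F3 | step 8 | 6,6-dimethyl-3-(3-methylbut-2-enyl)-5,6-dihydro-2H-pyran-2-ol | CC(C)=CCC1=CCC(C)(C)OC1O
F4 | step 8 | (3Z,8Z)-7,11-dihydroxy-4-iodo-3-methoxy-2,11-dimethyl-6,8-bis(3-methylbut-2-enyl)dodeca-3,8-dien-5-one (diastereomer mixture) | CC(C)/C(OC)=C(/I)C(=O)C(CC=C(C)C)C(O)/C(CC=C(C)C)=C\CC(C)(C)O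
F5 | step 3 | ethyl 2-(diethoxyphosphoryl)-5-methylhex-4-enoate | CCOC(=O)C(CC=C(C)C)P(=O)(OCC)OCC
F6 | step 3 | ethyl 5-methyl-2-methylidenehex-4-enoate | CCOC(=O)C(=C)CC=C(C)C
F7 | step 3 | 5-methyl-2-methylidenehex-4-enoic acid | OC(=O)C(=C)CC=C(C)C
F8 | step 3 | 2-methylpent-4-en-2-yl 5-methyl-2-methylidenehex-4-enoate | C=CCC(C)(C)OC(=O)C(=C)CC=C(C)C
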